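All constants were drawn at random within sensible limits; no experiment stands behind them.

The amounts were what differed: four flasks took different charges of substrate, while both nucleophiles and the capture agent stayed the same.

| flask | substrate | first nucleophile | second nucleophile | capture agent | time |
|---|---|---|---|---|---|
| Friday's | 0.0060 M | 0.0400 M | 0.0210 M | 6.00 mM | 50 h |
| Wednesday's | 0.020 M | 0.0400 M | 0.0210 M | 6.00 mM | 50 h |
| Tuesday's | 0.060 M | 0.0400 M | 0.0210 M | 6.00 mM | 50 h |
| Sunday's | 0.20 M | 0.0400 M | 0.0210 M | 6.00 mM | 50 h |

    substrate → open intermediate (k1 = 0.10 h⁻¹)
    first nucleophile + open intermediate → target (k2 = 7.2 M⁻¹ h⁻¹)
    second nucleophile + open intermediate → other capture product (k3 = 350 M⁻¹ h⁻¹)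
    open intermediate → solvolysis product (k4 = 0.30 h⁻¹)
    open intermediate + capture agent → trapped intermediate (k5 = 0.40 M⁻¹ h⁻¹)
    target → over-reaction product (k6 = 0.023 h⁻¹)

* amount of target at the end, in percent of the substrate charged for Friday's, Wednesday's, Tuesday's, Sunday's, in this order
* how that number moves from the first to the last of them (rises all the way / hardly changes / rises, then falls / falls, then rises / falls all the way)

- "hardly changes" means that all values lie within two and a half points (for a concentration: within two and a half percent of the largest)
- run time (Friday's): 50 h

I worked with fractions left. The open intermediate goes to target at a rate proportional to its own level and to the first nucleophile, and to solvolysis product at a rate proportional to its own level. Its level therefore cancels in the ratio of those two rates, and the second nucleophile does not appear in that ratio. So with each bit of solvolysis product formed, the first nucleophile falls by a constant fraction of what it has left. I named the rate constant of step 2 over that of step 4 the toll, the fractional loss of first nucleophile per unit concentration of solvolysis product formed, a kind of selectivity factor: 24.0 M⁻¹. The fraction of first nucleophile left is then the exponential of minus the toll, times the substrate charge, times the fraction of that charge that became solvolysis product.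

I tried this on Sunday's flask. After 50 h the fraction of substrate left is 0.674%. The capture step runs at 0.00240 h⁻¹, slower than solvolysis at 0.30 h⁻¹, so I dropped it. The second nucleophile can take 10.5% of Sunday's charge and the first 20.0%. If both were used up, solvolysis product would be 68.8% of the charge. The toll then leaves 3.67% of the first nucleophile, so the guess nearly holds, and target made comes to 19.3% of the charge. Target also decays, and a fraction 31.7% of any made at the very start stays until the end, which would leave 6.12%. Later-made target keeps more, so I committed to a little above that for Sunday's flask.

In Friday's flask the second nucleophile is 350% of the charge. It captures at 7.35 h⁻¹ against 0.288 h⁻¹ for the first nucleophile, so the target's opening share is 3.63%. I left Tuesday's flask unreckoned.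

The forecast gave 1.7%, 3%, 12% and 7.5%, with the shape rises, then falls, and said that on Sunday's flask the target “forms early, so it decays longest”. The simulation gave 1.70%, 3.02%, 12.3% and 7.38%, so the row rises, then falls.

In Sunday's flask the 68.7% of solvolysis product at 50.0 h, put through the toll 24.0 M⁻¹, gives 3.69% of the first nucleophile left, and the flask held 3.69%. In Tuesday's flask the 36.6% of solvolysis product gives by the same toll 59.1% left, and the flask held 59.1%.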